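**Plan**
- Retrosynthetic cuts, in order: C2–C1' (aryl addition to a chromone); O1–C2 and C2–C3 (enaminone closure of ring C); C3–C4 (methyl onto an acyl chloride); C4a–C8a (Claisen closure of ring A); C6–C7 and C4a–C5 (the two arm acylations of the open chain); C6–C8'' (sp3–sp2 cross-coupling on an 8-iodoflavone).
- Forward: the flavone rings come with apigenin; a seven-carbon chain is grown on C8'' and folded into ring A; ring C is then closed as a chromone through the oxygen on C8a; ring B is attached last at C2.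
- Enabling feature: ring A of the flavanone (C4a, C5, C6, C7, C8, C8a) carries oxygen on C5, C7 and C8a and carbon on C4a (C4) and C6 (C8''). This is the alternating pattern of a folded dimethyl 3,5-dioxoheptanedioate whose central carbon (future C6) bears the flavone.
- Stereochemistry: the only stereocentre, C2 (S), is set by a rhodium/(S)-biaryl bisphosphine-catalysed conjugate arylation of the chromone; nothing afterwards can epimerize it.

Key step: step 8

Abbreviation: Fl = 5,7-bis(benzyloxy)-2-[4-(benzyloxy)phenyl]-4-oxo-4H-chromen-8-yl (tri-O-benzylapigenin-8-yl). Unprimed locants are the flavanone, primed its ring B, double-primed the flavone. cod = 1,5-cyclooctadiene, dba = dibenzylideneacetone.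

Remark: the target defines only C2; rotation about the C6–C8'' axis (four ortho oxygen substituents) may be slow, so the hexa-O-benzyl flavanone and the target may form as two atropisomers about this axis, which is left uncontrolled.

Remark: the (S)-ligand of step 15 is assigned by analogy with rhodium/(S)-biaryl bisphosphine aryl additions to six-membered cyclic enones, whose facial sense corresponds to 2S here; the sense would be confirmed on 5,7-bis(benzyloxy)chromone first.

**Step 1**
Reactants: 1 apigenin
Product: 2 5,7-bis(benzyloxy)-2-[4-(benzyloxy)phenyl]-4H-chromen-4-one (tri-O-benzylapigenin)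
Conditions: BnBr (4 equiv), K2CO3, DMF, 80 °C
Reagents that add atoms: benzyl bromide, BrCc1ccccc1
Why: Williamson ether synthesis; heat and excess halide also alkylate the hydrogen-bonded 5''-OH, and full O-alkylation is what later steers iodination to C8''.

**Step 2**
Reactants: 2 tri-O-benzylapigenin
Product: 3 5,7-bis(benzyloxy)-2-[4-(benzyloxy)phenyl]-8-iodo-4H-chromen-4-one (Fl–I)
Conditions: N-iodosuccinimide (1.05 equiv), CF3CO2H (cat.), CH2Cl2/MeCN, 0 °C → rt
Reagents that add atoms: N-iodosuccinimide, O=C1CCC(=O)N1I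
Why: Electrophilic aromatic iodination; in 5-O-alkylated 5,7-dioxygenated flavones C8 (ortho to the ring oxygen and one ether, para to the other) is attacked in preference to C6, which is flanked by two benzyloxy groups, and the less electron-rich ring B and C3 should not compete.

**Step 3**
Reactants: 3 Fl–I; 4 (2-ethoxy-2-oxoethyl)zinc bromide
Product: 5 ethyl 2-Fl-acetate
Conditions: Pd2(dba)3 (2.5 mol %), XPhos (10 mol %), THF, 60 °C
Reagents that add atoms: none
Why: Negishi-type coupling of a Reformatsky reagent (neutral α-arylation of an ester): zerovalent palladium inserts into the C–I bond, the zinc enolate transmetalates and reductive elimination forms C8''–CH2; the bulky biarylphosphine copes with the di-ortho-substituted iodide and the weakly basic zinc enolate leaves the pyranone carbonyl alone.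

**Step 4**
Reactants: 5 ethyl 2-Fl-acetate
Product: 6 2-Fl-acetic acid
Conditions: LiOH·H2O, THF/MeOH/H2O, rt; then 1 M HCl
Reagents that add atoms: lithium hydroxide, [Li+].[OH-]
Why: Saponification of an unhindered arylacetic ester, which proceeds at room temperature where hydroxide does not open the flavone ring.

**Step 5**
Reactants: 6 2-Fl-acetic acid; 7 potassium methyl malonate
Product: 9 methyl 4-Fl-3-oxobutanoate, via acyl imidazolide 8 (not isolated)
Conditions: 1,1'-carbonyldiimidazole, THF, rt; then MeO2CCH2CO2K, MgCl2, Et3N, MeCN/THF, rt → 45 °C; 1 M HCl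
Reagents that add atoms: none
Why: Masamune–Brooks homologation: the acyl imidazolide acylates the magnesium enolate of the malonate half-ester at carbon and decarboxylation gives the β-keto ester under nearly neutral conditions that spare the flavone.

**Step 6**
Reactants: 9 methyl 4-Fl-3-oxobutanoate
Product: 11 1-methoxy-4-Fl-1,3-bis(trimethylsilyloxy)buta-1,3-diene, via silyl enol ether 10 (not isolated)
Conditions: Me3SiCl, Et3N, toluene, rt; filter, concentrate; LiN(i-Pr)2 (1.3 equiv), THF, −78 °C; Me3SiCl, −78 °C → rt; used crude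
Reagents that add atoms: chlorotrimethylsilane, C[Si](C)(C)Cl
Why: Standard two-stage preparation of a 1,3-bis(silyl enol ether): O-silylation of the enol, then deprotonation of the benzylic γ-CH2 (far more acidic than flavone C3''–H) by the non-nucleophilic amide and O-silylation, giving a neutral equivalent of the β-keto ester dianion.

**Step 7**
Reactants: 11 bis(silyl enol ether); 12 methyl malonyl chloride (methyl 3-chloro-3-oxopropanoate)
Product: 13 dimethyl 4-Fl-3,5-dioxoheptanedioate
Conditions: CH2Cl2, −78 °C → rt; then dilute aq. HCl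
Reagents that add atoms: none
Why: Vinylogous Mukaiyama-type C-acylation: 1,3-bis(silyl enol ethers) of β-keto esters react with acid chlorides at the terminal γ-carbon, a reaction known with methyl malonyl chloride to give 3,5-dioxopimelates, and the neutral diene avoids the proton transfer that the acidic malonyl CH2 would cause with a metal enolate.

**Step 8**
Reactants: 13 dimethyl 4-Fl-3,5-dioxoheptanedioate
Product: 14 methyl 3-Fl-2,4,6-trihydroxybenzoate
Conditions: NaOMe (4 equiv), MeOH, 0 °C → 50 °C; then cold 1 M HCl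
Reagents that add atoms: none
Why: Methoxide converts 13 into its polyanion, the C2 carbanion (between the C1 ester and the C3 ketone) adds to the C7 ester carbonyl, methoxide leaves, and the cyclohexane-1,3,5-trione tautomerizes to the phloroglucinol, whose deprotonation drains all preceding equilibria. The closest known reaction is the base-mediated intramolecular Claisen (Dieckmann-type) cyclization of 3,5-dioxoalkanedioates and 3,5,7-triketo esters to phloroglucinol carboxylates and acylphloroglucinols. The six-membered ring closes in a 6-exo-trig (enolendo) mode, chain C2 onto C7, which is C4a–C8a of the target. No stereocentre is formed. The step needs acylation on carbon rather than oxygen and a single constitution: the two arms of 13 are identical, so either closure gives 14 with the flavonyl carbon between two hydroxyls and the surviving ester on the future C4a. Lactonization to the 4-hydroxy-2-pyranone is reopened by methoxide, whereas the carbocycle is locked by aromatization.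

**Step 9**
Reactants: 14 methyl 3-Fl-2,4,6-trihydroxybenzoate
Product: 15 methyl 3-Fl-2-hydroxy-4,6-bis(methoxymethoxy)benzoate
Conditions: MeOCH2Cl (2.3 equiv), i-Pr2NEt, CH2Cl2, 0 °C → rt
Reagents that add atoms: chloromethyl methyl ether, COCCl
Why: Selective acetalization of phenols: the para hydroxyl and the ortho hydroxyl next to C5–H react, while the hydroxyl wedged between the ester and the flavonyl group is hydrogen-bonded to the ester carbonyl and shielded, as in the usual bis-protection of 2,4,6-trihydroxyaryl carbonyl compounds.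

**Step 10**
Reactants: 15 methyl 3-Fl-2-hydroxy-4,6-bis(methoxymethoxy)benzoate
Product: 16 methyl 2-(benzyloxy)-3-Fl-4,6-bis(methoxymethoxy)benzoate
Conditions: BnBr, Cs2CO3, Bu4NI (cat.), DMF, 50 °C
Reagents that add atoms: benzyl bromide, BrCc1ccccc1
Why: Williamson etherification of the remaining chelated phenol under forcing but standard conditions, which fixes a benzyl group on the oxygen (future O5) that must not close ring C.

**Step 11**
Reactants: 16 methyl 2-(benzyloxy)-3-Fl-4,6-bis(methoxymethoxy)benzoate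
Product: 17 2-(benzyloxy)-3-Fl-4,6-bis(methoxymethoxy)benzoic acid
Conditions: n-PrSLi (from n-PrSH and n-BuLi), HMPA, rt; then cold 0.5 M HCl to pH 4
Reagents that add atoms: none
Why: SN2 dealkylation of a methyl ester by a thiolate, which attacks the unhindered O-methyl carbon and is therefore indifferent to the di-ortho-substituted carbonyl that blocks saponification; at room temperature aryl benzyl ethers, the acetals and the flavone should not be cleaved.

**Step 12**
Reactants: 17 2-(benzyloxy)-3-Fl-4,6-bis(methoxymethoxy)benzoic acid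
Product: 19 1-[2-(benzyloxy)-3-Fl-4,6-bis(methoxymethoxy)phenyl]ethan-1-one, via acid chloride 18 (not isolated)
Conditions: Me2C=C(Cl)NMe2, CH2Cl2, 0 °C → rt; evaporate; Me2CuLi (from MeLi and CuI, copper monoiodide), Et2O/THF, −78 °C; aq. NH4Cl
Reagents that add atoms: lithium dimethylcuprate, [Li+].C[Cu-]C
Why: Acid chloride formation with a neutral α-chloroenamine (no HCl, so the acetals survive) followed by the classical ketone synthesis from an acid chloride and a lithium dialkylcuprate, which at −78 °C attacks neither the product ketone nor the β,β-disubstituted flavone enone.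

**Step 13**
Reactants: 19 methyl ketone
Product: 21 5-(benzyloxy)-6-Fl-7-hydroxy-4H-chromen-4-one, via enaminone 20 (not isolated)
Conditions: Me2NCH(OMe)2, toluene, 100 °C; evaporate; 2 M HCl, MeOH/THF, 40 °C
Reagents that add atoms: N,N-dimethylformamide dimethyl acetal, COC(OC)N(C)C
Why: Enaminone route to chromones: the methyl ketone condenses with the amide acetal, then acid removes both acetals and the freed hydroxyl on C8a (the only free ortho oxygen, since O5 is benzylated) adds to the enaminone and expels dimethylamine in a 6-endo-trig addition–elimination, which fixes the 6-aryl constitution.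

**Step 14**
Reactants: 21 5-(benzyloxy)-6-Fl-7-hydroxy-4H-chromen-4-one
Product: 22 5,7-bis(benzyloxy)-6-Fl-4H-chromen-4-one
Conditions: BnBr, K2CO3, DMF, rt
Reagents that add atoms: benzyl bromide, BrCc1ccccc1
Why: Williamson etherification of the acidic 7-hydroxychromone, so that no free phenol protonates or binds the rhodium aryl species in the next step.

**Step 15**
Reactants: 22 5,7-bis(benzyloxy)-6-Fl-4H-chromen-4-one; 23 4-(benzyloxy)phenylboronic acid
Product: 24 (2S)-5,7-bis(benzyloxy)-2-[4-(benzyloxy)phenyl]-6-Fl-chroman-4-one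
Conditions: [Rh(OH)(cod)]2 (2.5 mol %), (S)-MeO-F12-BIPHEP (6 mol %), toluene/H2O 10:1, 40 °C
Reagents that add atoms: none
Why: Rhodium-catalysed asymmetric 1,4-addition of an arylboronic acid to a chromone (Hayashi–Miyaura type): transmetalation, insertion of C2=C3 into the Rh–aryl bond on the enantioface left open by the electron-poor (S)-biaryl bisphosphine, and protonation of the rhodium enolate by water set C2 as S under catalyst control, while the 2-aryl-substituted flavone enone is too hindered to insert.

**Step 16**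
Reactants: 24 hexa-O-benzyl flavanone
Product: 25 (2S)-6-[5,7-dihydroxy-2-(4-hydroxyphenyl)-4-oxo-4H-chromen-8-yl]-5,7-dihydroxy-2-(4-hydroxyphenyl)chroman-4-one (target)
Conditions: H2 (1 atm), 10% Pd/C, THF/MeOH, rt; stopped after uptake of six equivalents
Reagents that add atoms: none
Why: Hydrogenolysis of six aryl benzyl ethers over palladium under neutral conditions, which cannot epimerize C2 (no base, no ring opening to the chalcone) and, if stopped at the calculated uptake, should leave the aryl ketone, the flavone double bond and the benzylic C2–O bond intact.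

**Compound list**
1 | apigenin | O=c1cc(-c2ccc(O)cc2)oc2cc(O)cc(O)c12 | starting material
2 | 5,7-bis(benzyloxy)-2-[4-(benzyloxy)phenyl]-4H-chromen-4-one | O=c1cc(-c2ccc(OCc3ccccc3)cc2)oc2cc(OCc3ccccc3)cc(OCc3ccccc3)c12 | intermediate
3 | 5,7-bis(benzyloxy)-2-[4-(benzyloxy)phenyl]-8-iodo-4H-chromen-4-one (Fl–I) | Ic1c(OCc2ccccc2)cc(OCc2ccccc2)c2c(=O)cc(-c3ccc(OCc4ccccc4)cc3)oc12 | intermediate
4 | (2-ethoxy-2-oxoethyl)zinc bromide | CCOC(=O)C[Zn]Br | starting material
5 | ethyl 2-Fl-acetate | CCOC(=O)Cc1c(OCc2ccccc2)cc(OCc2ccccc2)c2c(=O)cc(-c3ccc(OCc4ccccc4)cc3)oc12 | intermediate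
6 | 2-Fl-acetic acid | OC(=O)Cc1c(OCc2ccccc2)cc(OCc2ccccc2)c2c(=O)cc(-c3ccc(OCc4ccccc4)cc3)oc12 | intermediate
7 | potassium methyl malonate | COC(=O)CC(=O)[O-].[K+] | starting material
8 | 1-(2-Fl-acetyl)imidazole | O=C(Cc1c(OCc2ccccc2)cc(OCc2ccccc2)c2c(=O)cc(-c3ccc(OCc4ccccc4)cc3)oc12)n1ccnc1 | intermediate (not isolated)
9 | methyl 4-Fl-3-oxobutanoate | COC(=O)CC(=O)Cc1c(OCc2ccccc2)cc(OCc2ccccc2)c2c(=O)cc(-c3ccc(OCc4ccccc4)cc3)oc12 | intermediate
10 | methyl 4-Fl-3-(trimethylsilyloxy)but-2-enoate (double-bond geometry not controlled) | COC(=O)C=C(O[Si](C)(C)C)Cc1c(OCc2ccccc2)cc(OCc2ccccc2)c2c(=O)cc(-c3ccc(OCc4ccccc4)cc3)oc12 | intermediate (not isolated)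
11 | 1-methoxy-4-Fl-1,3-bis(trimethylsilyloxy)buta-1,3-diene (double-bond geometry not controlled) | COC(O[Si](C)(C)C)=CC(O[Si](C)(C)C)=Cc1c(OCc2ccccc2)cc(OCc2ccccc2)c2c(=O)cc(-c3ccc(OCc4ccccc4)cc3)oc12 | intermediate
12 | methyl malonyl chloride (methyl 3-chloro-3-oxopropanoate) | COC(=O)CC(=O)Cl | starting material
13 | dimethyl 4-Fl-3,5-dioxoheptanedioate | COC(=O)CC(=O)C(C(=O)CC(=O)OC)c1c(OCc2ccccc2)cc(OCc2ccccc2)c2c(=O)cc(-c3ccc(OCc4ccccc4)cc3)oc12 | intermediate
14 | methyl 3-Fl-2,4,6-trihydroxybenzoate | COC(=O)c1c(O)cc(O)c(-c2c(OCc3ccccc3)cc(OCc3ccccc3)c3c(=O)cc(-c4ccc(OCc5ccccc5)cc4)oc23)c1O | intermediate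
15 | methyl 3-Fl-2-hydroxy-4,6-bis(methoxymethoxy)benzoate | COC(=O)c1c(OCOC)cc(OCOC)c(-c2c(OCc3ccccc3)cc(OCc3ccccc3)c3c(=O)cc(-c4ccc(OCc5ccccc5)cc4)oc23)c1O | intermediate
16 | methyl 2-(benzyloxy)-3-Fl-4,6-bis(methoxymethoxy)benzoate | COC(=O)c1c(OCOC)cc(OCOC)c(-c2c(OCc3ccccc3)cc(OCc3ccccc3)c3c(=O)cc(-c4ccc(OCc5ccccc5)cc4)oc23)c1OCc1ccccc1 | intermediate
17 | 2-(benzyloxy)-3-Fl-4,6-bis(methoxymethoxy)benzoic acid | OC(=O)c1c(OCOC)cc(OCOC)c(-c2c(OCc3ccccc3)cc(OCc3ccccc3)c3c(=O)cc(-c4ccc(OCc5ccccc5)cc4)oc23)c1OCc1ccccc1 | intermediate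
18 | 2-(benzyloxy)-3-Fl-4,6-bis(methoxymethoxy)benzoyl chloride | ClC(=O)c1c(OCOC)cc(OCOC)c(-c2c(OCc3ccccc3)cc(OCc3ccccc3)c3c(=O)cc(-c4ccc(OCc5ccccc5)cc4)oc23)c1OCc1ccccc1 | intermediate (not isolated)
19 | 1-[2-(benzyloxy)-3-Fl-4,6-bis(methoxymethoxy)phenyl]ethan-1-one | CC(=O)c1c(OCOC)cc(OCOC)c(-c2c(OCc3ccccc3)cc(OCc3ccccc3)c3c(=O)cc(-c4ccc(OCc5ccccc5)cc4)oc23)c1OCc1ccccc1 | intermediate
20 | (E)-1-[2-(benzyloxy)-3-Fl-4,6-bis(methoxymethoxy)phenyl]-3-(dimethylamino)prop-2-en-1-one | CN(C)/C=C/C(=O)c1c(OCOC)cc(OCOC)c(-c2c(OCc3ccccc3)cc(OCc3ccccc3)c3c(=O)cc(-c4ccc(OCc5ccccc5)cc4)oc23)c1OCc1ccccc1 | intermediate (not isolated)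
21 | 5-(benzyloxy)-6-Fl-7-hydroxy-4H-chromen-4-one | O=c1ccoc2cc(O)c(-c3c(OCc4ccccc4)cc(OCc4ccccc4)c4c(=O)cc(-c5ccc(OCc6ccccc6)cc5)oc34)c(OCc3ccccc3)c12 | intermediate
22 | 5,7-bis(benzyloxy)-6-Fl-4H-chromen-4-one | O=c1ccoc2cc(OCc3ccccc3)c(-c3c(OCc4ccccc4)cc(OCc4ccccc4)c4c(=O)cc(-c5ccc(OCc6ccccc6)cc5)oc34)c(OCc3ccccc3)c12 | intermediate
23 | 4-(benzyloxy)phenylboronic acid | OB(O)c1ccc(OCc2ccccc2)cc1 | starting material
24 | (2S)-5,7-bis(benzyloxy)-2-[4-(benzyloxy)phenyl]-6-Fl-chroman-4-one | O=C1C[C@@H](c2ccc(OCc3ccccc3)cc2)Oc2cc(OCc3ccccc3)c(-c3c(OCc4ccccc4)cc(OCc4ccccc4)c4c(=O)cc(-c5ccc(OCc6ccccc6)cc5)oc34)c(OCc3ccccc3)c21 | intermediate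
25 | (2S)-6-[5,7-dihydroxy-2-(4-hydroxyphenyl)-4-oxo-4H-chromen-8-yl]-5,7-dihydroxy-2-(4-hydroxyphenyl)chroman-4-one | O=C1C[C@@H](c2ccc(O)cc2)Oc2cc(O)c(-c3c(O)cc(O)c4c(=O)cc(-c5ccc(O)cc5)oc34)c(O)c21 | target

**Step count**
Total steps: 16. Longest linear sequence: 16 (steps 1–16 from apigenin; 4, 7, 12 and 23 are purchased).

**Steps most likely to fail**

Step 7. The acid chloride may react at oxygen or at C2 of the ketene acetal, or not at all, because the nucleophilic C4 is shielded by the di-ortho-substituted flavonyl group. The fallback sets out from 9 and reverses the order of bond formation: the small acyl group goes onto the hindered carbon first, and the two-carbon extension is then made at an unhindered acyl carbon. Double deprotonation of 9 with LiN(i-Pr)2 (2.2 equiv, THF, −78 °C) should give the C2,C4-dianion, which phenyl chloroformate acylates at the more reactive C4 to give methyl phenyl 2-Fl-3-oxopentanedioate F1. A decarboxylative Claisen reaction of this activated aryl ester with 7, MgCl2 and Et3N at 40 °C follows; the acidic ester can lose phenoxide by E1cB to an acylketene that the magnesium malonate captures at carbon. Decarboxylation comes back to the route at 13.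

Step 8. Lactonization through oxygen to the 4-hydroxy-2-pyranone, or retro-Claisen loss of a malonyl arm, may outrun carbocyclization under methoxide. The fallback sets out from 13 and makes the lactone deliberately: DBU in toluene at 80 °C should give methyl 2-(5-Fl-4-hydroxy-2-oxo-2H-pyran-6-yl)acetate F2. Heating F2 with Mg(OMe)2 in methanol then effects the known pyranone-to-phloroglucinol ring transformation. The magnesium-chelated enolate of the exocyclic ester attacks the lactone carbonyl, so the same C4a–C8a bond forms with the enol lactone as acyl donor. This comes back to the route at 14.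

Step 15. Slow insertion with protodeboronation, β-aryloxide elimination from the rhodium enolate (ring opening to a chalcone) or insufficient facial control may spoil the conjugate arylation. The fallback sets out from 19 and closes ring C by oxa-Michael addition instead. Claisen–Schmidt condensation of 19 with 4-(benzyloxy)benzaldehyde (KOH, EtOH/THF, rt) should give (E)-1-[2-(benzyloxy)-3-Fl-4,6-bis(methoxymethoxy)phenyl]-3-[4-(benzyloxy)phenyl]prop-2-en-1-one F3. Mild methanolic HCl removes both acetals to give (E)-1-[2-(benzyloxy)-3-Fl-4,6-dihydroxyphenyl]-3-[4-(benzyloxy)phenyl]prop-2-en-1-one F4. A cinchona-derived bifunctional thiourea (the pseudoenantiomer that delivers 2S) in toluene cyclizes F4 through the only free ortho hydroxyl to (2S)-5-(benzyloxy)-2-[4-(benzyloxy)phenyl]-6-Fl-7-hydroxychroman-4-one F5. Hydrogenolysis as in step 16 comes back to the route at 25.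

**Further compounds**
F1 | step 7 | methyl phenyl 2-Fl-3-oxopentanedioate | COC(=O)CC(=O)C(C(=O)Oc1ccccc1)c1c(OCc2ccccc2)cc(OCc2ccccc2)c2c(=O)cc(-c3ccc(OCc4ccccc4)cc3)oc12
F2 | step 8 | methyl 2-(5-Fl-4-hydroxy-2-oxo-2H-pyran-6-yl)acetate | COC(=O)Cc1oc(=O)cc(O)c1-c1c(OCc2ccccc2)cc(OCc2ccccc2)c2c(=O)cc(-c3ccc(OCc4ccccc4)cc3)oc12
F3 | step 15 | (E)-1-[2-(benzyloxy)-3-Fl-4,6-bis(methoxymethoxy)phenyl]-3-[4-(benzyloxy)phenyl]prop-2-en-1-one | O=C(/C=C/c1ccc(OCc2ccccc2)cc1)c1c(OCOC)cc(OCOC)c(-c2c(OCc3ccccc3)cc(OCc3ccccc3)c3c(=O)cc(-c4ccc(OCc5ccccc5)cc4)oc23)c1OCc1ccccc1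
F4 | step 15 | (E)-1-[2-(benzyloxy)-3-Fl-4,6-dihydroxyphenyl]-3-[4-(benzyloxy)phenyl]prop-2-en-1-one | O=C(/C=C/c1ccc(OCc2ccccc2)cc1)c1c(O)cc(O)c(-c2c(OCc3ccccc3)cc(OCc3ccccc3)c3c(=O)cc(-c4ccc(OCc5ccccc5)cc4)oc23)c1OCc1ccccc1
F5 | step 15 | (2S)-5-(benzyloxy)-2-[4-(benzyloxy)phenyl]-6-Fl-7-hydroxychroman-4-one | O=C1C[C@@H](c2ccc(OCc3ccccc3)cc2)Oc2cc(O)c(-c3c(OCc4ccccc4)cc(OCc4ccccc4)c4c(=O)cc(-c5ccc(OCc6ccccc6)cc5)oc34)c(OCc3ccccc3)c21
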